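C2–C1' is cut first, after release of 5-OH, 4'-OH and 11-OH. It joins ring C to ring B inside the seven-membered oxepine (C2, C3, C9, C10, O, C2', C1'). The cut is possible because C2–H is the only C–H of a 3-alkylated pyranone ring C, is acidified by O1, and is held opposite a C1'–Br bond by the C9–C10–O tether.
Further cuts: O1–C2 and C2=C3 (one carbon from DMF-DMA), C4–C4a (aryllithium plus aldehyde), C10–O (Mitsunobu), both C11–CH3 bonds (MeMgBr), C3–C9 (copper-catalysed vinyl opening of a glycidate), and the side-chain C=C on C6 (Wittig).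
Forward order: the ring B phenol is etherified with the chiral chain, the chain end is raised to the C4 aldehyde, ring A is added as an aryllithium, ring C is closed, and the oxepine is the last ring to close.
Stereochemistry: C10 comes from methyl (S)-glycidate and is inverted once, in the Mitsunobu step, to R. The coupling aldehyde carries this centre in the γ position, so it cannot epimerise. The E alkene is reached by radical equilibration.
Protection: 11-OH travels as its TBS ether, so that no tertiary alkoxide can couple to C1' (six-membered 1,4-benzodioxane) in the palladium step. The 5-O-methyl and 4'-O-MOM groups fall at the end.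

Key step: step 14

Numbering: flavone numbering is used (ring A C5–C8, ring C O1–C4, ring B C1'–C6'). C9 is the CH2 on C3, C10 is the stereocentre, and C11 is the C(CH3)2O carbon.

Step 1
Reactants: 1 4-bromoresorcinol
Product: 2 2-bromo-5-(methoxymethoxy)phenol
Conditions: MOMCl (1.0 equiv), i-Pr2NEt (1.1 equiv), CH2Cl2, −10 → 0 °C
Reagents that add atoms: chloromethyl methyl ether (MOMCl), COCCl
Why: Base-mediated O-alkylation (Williamson-type acetal formation) with one equivalent of MOMCl should take the open hydroxyl para to bromine, because the hydroxyl next to bromine is shielded and less nucleophilic, and the minor bis-ether and regioisomer are removed by chromatography.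

Step 2
Reactants: 3 methyl (S)-glycidate
Product: 4 methyl (2S)-2-hydroxypent-4-enoate
Conditions: CH2=CHMgBr (1.3 equiv), CuBr·SMe2 (20 mol %), THF, −78 → −40 °C; aq. NH4Cl
Reagents that add atoms: vinylmagnesium bromide, C=C[Mg]Br
Why: Copper-catalysed SN2 opening of a terminal epoxide by a vinyl Grignard reagent occurs at the unsubstituted carbon faster than the ester is attacked at low temperature, so the C–O bond at the stereocentre is untouched and the S configuration is kept.

Step 3
Reactants: 2 2-bromo-5-(methoxymethoxy)phenol; 4 methyl (2S)-2-hydroxypent-4-enoate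
Product: 5 methyl (2R)-2-[2-bromo-5-(methoxymethoxy)phenoxy]pent-4-enoate
Conditions: PPh3, DIAD, PhMe, 0 °C → rt
Reagents that add atoms: none
Why: The Mitsunobu reaction of an α-hydroxy ester with an acidic ortho-bromophenol runs by SN2 displacement of the oxyphosphonium group, which inverts the carbinol carbon and so sets C10 as R.

Step 4
Reactants: 5 methyl (2R)-2-[2-bromo-5-(methoxymethoxy)phenoxy]pent-4-enoate
Product: 6 (3R)-3-[2-bromo-5-(methoxymethoxy)phenoxy]-2-methylhex-5-en-2-ol
Conditions: MeMgBr (3.5 equiv), THF, −20 → 0 °C; aq. NH4Cl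
Reagents that add atoms: methylmagnesium bromide, C[Mg]Br
Why: Double Grignard addition to the activated α-aryloxy ester builds the C11 dimethylcarbinol faster than the α-proton is removed, while aryl bromide and MOM acetal are inert to MeMgBr, so C10 should stay R.

Step 5
Reactants: 6 (3R)-3-[2-bromo-5-(methoxymethoxy)phenoxy]-2-methylhex-5-en-2-ol
Product: 7 tert-butyldimethylsilyl ether of 6
Conditions: TBSOTf (1.5 equiv), 2,6-lutidine (2.5 equiv), CH2Cl2, 0 °C → rt
Reagents that add atoms: tert-butyldimethylsilyl triflate, CC(C)(C)[Si](C)(C)OS(=O)(=O)C(F)(F)F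
Why: Silylation of a hindered tertiary alcohol with a silyl triflate and a non-nucleophilic pyridine base is standard and fast enough to leave the aryl acetal alone, and the TBS ether prevents lactol formation in step 7 and palladium alkoxide chemistry in step 14.

Step 6
Reactants: 7 tert-butyldimethylsilyl ether of 6
Product: 9 (4R)-4-[2-bromo-5-(methoxymethoxy)phenoxy]-5-[(tert-butyldimethylsilyl)oxy]-5-methylhexan-1-ol, via B-alkyl-9-BBN adduct 8 (not isolated)
Conditions: 9-BBN (1.5 equiv), THF, 0 °C → rt; then NaOH (aq), H2O2, 0 °C → rt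
Reagents that add atoms: hydrogen peroxide, OO; 9-borabicyclo[3.3.1]nonane, B1C2CCCC1CCC2 (its atoms are held only in 8)
Why: Hydroboration–oxidation with the bulky 9-BBN places boron on the terminal carbon of the monosubstituted alkene (anti-Markovnikov), and alkaline peroxide leaves aryl bromide, acetal and silyl ether intact.

Step 7
Reactants: 9 (4R)-4-[2-bromo-5-(methoxymethoxy)phenoxy]-5-[(tert-butyldimethylsilyl)oxy]-5-methylhexan-1-ol
Product: 10 (4R)-4-[2-bromo-5-(methoxymethoxy)phenoxy]-5-[(tert-butyldimethylsilyl)oxy]-5-methylhexanal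
Conditions: Dess–Martin periodinane, CH2Cl2, 0 °C → rt
Reagents that add atoms: none
Why: Dess–Martin oxidation stops at the aldehyde under near-neutral conditions, and the stereocentre is γ to the new carbonyl group and therefore cannot epimerise.

Step 8
Reactants: 11 4-hydroxy-2,6-dimethoxybenzaldehyde
Product: 12 2,6-dimethoxy-4-(methoxymethoxy)benzaldehyde
Conditions: MOMCl (1.2 equiv), i-Pr2NEt (1.5 equiv), CH2Cl2, 0 °C → rt
Reagents that add atoms: chloromethyl methyl ether (MOMCl), COCCl
Why: O-alkylation of the acidic para-formyl phenol with MOMCl gives the acetal that masks the future O1 and later directs the lithiation.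

Step 9
Reactants: 12 2,6-dimethoxy-4-(methoxymethoxy)benzaldehyde
Product: 14 1,3-dimethoxy-5-(methoxymethoxy)-2-[(E)-3-methylbut-1-enyl]benzene, via Z-styrene 13 (not isolated)
Conditions: i-BuPPh3Br, KOt-Bu, THF, 0 °C; then 12, 0 °C → rt; crude olefin: PhSSPh (10 mol %), THF, visible light, 65 °C
Reagents that add atoms: isobutyltriphenylphosphonium bromide, CC(C)C[P+](c1ccccc1)(c1ccccc1)c1ccccc1.[Br-]
Why: The Wittig reaction of the non-stabilised ylide builds the C=C bond mainly as the Z isomer, and reversible addition of phenylthiyl radicals then equilibrates it to the E isomer, which is favoured because a Z isopropyl group clashes with the two ortho methoxy groups, while addition–elimination of a radical cannot move the double bond.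

Step 10
Reactants: 14 1,3-dimethoxy-5-(methoxymethoxy)-2-[(E)-3-methylbut-1-enyl]benzene; 10 (4R)-4-[2-bromo-5-(methoxymethoxy)phenoxy]-5-[(tert-butyldimethylsilyl)oxy]-5-methylhexanal
Product: 16 (4R)-4-[2-bromo-5-(methoxymethoxy)phenoxy]-5-[(tert-butyldimethylsilyl)oxy]-1-{2,4-dimethoxy-6-(methoxymethoxy)-3-[(E)-3-methylbut-1-enyl]phenyl}-5-methylhexan-1-ol as a mixture of C1 epimers, via aryllithium 15 (not isolated)
Conditions: 14 (1.2 equiv), n-BuLi (1.15 equiv), THF, −78 → 0 °C; then 10, −78 °C; aq. NH4Cl
Reagents that add atoms: n-butyllithium, [Li]CCCC (lithium is held only in 15)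
Why: Directed ortho-metalation occurs at either of the two equivalent C–H positions flanked by OMOM and OMe, where two oxygen donors cooperate, and the aryllithium adds to the aldehyde at −78 °C far faster than it exchanges with the aryl bromide, the new carbinol centre being formed without control and erased in step 11.

Step 11
Reactants: 16 the C1-epimeric carbinols
Product: 17 (4R)-4-[2-bromo-5-(methoxymethoxy)phenoxy]-5-[(tert-butyldimethylsilyl)oxy]-1-{2,4-dimethoxy-6-(methoxymethoxy)-3-[(E)-3-methylbut-1-enyl]phenyl}-5-methylhexan-1-one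
Conditions: Dess–Martin periodinane, CH2Cl2, 0 °C → rt
Reagents that add atoms: none
Why: Dess–Martin oxidation of the benzylic alcohol gives the aryl ketone (C4) without touching styrene, acetals or silyl ether, and merges both epimers into one compound.

Step 12
Reactants: 17 the MOM-protected aryl ketone
Product: 18 (4R)-4-[2-bromo-5-(methoxymethoxy)phenoxy]-5-[(tert-butyldimethylsilyl)oxy]-1-{6-hydroxy-2,4-dimethoxy-3-[(E)-3-methylbut-1-enyl]phenyl}-5-methylhexan-1-one
Conditions: HCl (0.05 M in MeOH–CH2Cl2), 0 °C → rt, stopped when 17 is consumed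
Reagents that add atoms: none
Why: Acid-catalysed acetal methanolysis is fastest for the MOM ether ortho to the ketone, because the departing phenol is acidified by the acyl group and held by a hydrogen bond to the carbonyl oxygen, so very dilute acid should spare the ring B acetal and the tertiary TBS ether.

Step 13
Reactants: 18 the 2'-hydroxyaryl ketone
Product: 20 3-[(2R)-2-[2-bromo-5-(methoxymethoxy)phenoxy]-3-[(tert-butyldimethylsilyl)oxy]-3-methylbutyl]-5,7-dimethoxy-6-[(E)-3-methylbut-1-enyl]chromen-4-one, via enaminone 19 (not isolated)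
Conditions: Me2NCH(OMe)2 (5 equiv), PhMe, 110 °C
Reagents that add atoms: N,N-dimethylformamide dimethyl acetal, COC(OC)N(C)C
Why: Condensation of the α-methylene group with DMF-DMA gives the enaminone, and conjugate addition of the ortho phenol with loss of dimethylamine closes ring C (6-endo-trig addition–elimination) with C2 left as C–H, as in the known conversion of 2'-hydroxydihydrochalcones into 3-benzylchromones.

Step 14
Reactants: 20 the 3-alkylchromone with free C2–H and tethered 2-bromoaryl ether
Product: 21 5-O-methyl-4'-O-MOM-11-O-TBS derivative of the target tetracycle (10R)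
Conditions: Pd(OAc)2 (10 mol %), PCy3·HBF4 (20 mol %), K2CO3 (3 equiv), PivOH (30 mol %), DMA (0.01 M), 110 °C
Reagents that add atoms: none
Why: Zerovalent palladium formed from Pd(OAc)2 and PCy3 inserts into the C1'–Br bond, pivalate replaces bromide on the divalent palladium aryl complex and removes C2–H of ring C in a concerted metalation–deprotonation, and reductive elimination from the eight-membered palladacycle forges C2–C1'. The closest known chemistry is the carboxylate-assisted intramolecular direct arylation of heteroarene C–H bonds by tethered aryl bromides, which reaches seven-membered rings and has been applied to C2–H of chromones. The oxepine (C2, C3, C9, C10, O, C2', C1') closes in a formal 7-endo-trig sense because both carbons of C2=C3 become ring members, and a Heck-type carbopalladation that places the aryl group on the β-carbon C2, followed by base-induced elimination through the palladium enolate, would lead to the same flavone. No stereocentre is created, and C10 keeps its R configuration because it takes part in no bond change and its C–H is not acidic. Selectivity is needed against the sp3 C–H bonds of C9 and the gem-dimethyl group, against the ring A styrene and against C–O coupling: C3 is blocked and C2–H is the only acidic sp2 C–H that the tether can bring to palladium, the hindered 1,2-disubstituted styrene can react only intermolecularly and is held back by dilution, and the TBS ether removes the tertiary alkoxide that would otherwise close a six-membered 1,4-benzodioxane.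

Step 15
Reactants: 21 the protected tetracycle
Product: 22 4'-O-MOM-11-O-TBS derivative of the target (5-OH free)
Conditions: MgI2·OEt2 (3 equiv), PhMe–Et2O, 60 °C; aq. NH4Cl
Reagents that add atoms: none
Why: Magnesium binds the C4 carbonyl and the peri 5-methoxy oxygen in a six-membered chelate and iodide takes the methyl group by SN2 attack (chelation-assisted aryl ether cleavage), so the 7-methoxy group, the oxepine ether, the acetal and the silyl ether, which cannot chelate, should survive, and no strongly ionising Lewis acid meets the C10–C11 unit.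

Step 16
Reactants: 22 4'-O-MOM-11-O-TBS derivative of the target
Product: 23 target CNP0216454.1
Conditions: HCl (1.25 M in MeOH), 40 °C
Reagents that add atoms: none
Why: Acid-catalysed methanolysis removes the aryl MOM acetal and the TBS ether in one operation under conditions that alkenyl-substituted flavones and tertiary carbinols normally tolerate, and C10 is not involved.

Compound list
1 | 4-bromoresorcinol | Oc1ccc(Br)c(O)c1 | starting material
2 | 2-bromo-5-(methoxymethoxy)phenol | COCOc1ccc(Br)c(O)c1 | intermediate
3 | methyl (S)-glycidate | COC(=O)[C@@H]1CO1 | starting material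
4 | methyl (2S)-2-hydroxypent-4-enoate | C=CC[C@@H](C(=O)OC)O | intermediate
5 | methyl (2R)-2-[2-bromo-5-(methoxymethoxy)phenoxy]pent-4-enoate | C=CC[C@H](C(=O)OC)Oc1cc(OCOC)ccc1Br | intermediate
6 | (3R)-3-[2-bromo-5-(methoxymethoxy)phenoxy]-2-methylhex-5-en-2-ol | C=CC[C@H](C(C)(C)O)Oc1cc(OCOC)ccc1Br | intermediate
7 | tert-butyldimethylsilyl ether of 6 | C=CC[C@H](C(C)(C)O[Si](C)(C)C(C)(C)C)Oc1cc(OCOC)ccc1Br | intermediate
8 | B-alkyl-9-BBN adduct of 7 (boron on the terminal carbon; not isolated) | B1(CCC[C@H](C(C)(C)O[Si](C)(C)C(C)(C)C)Oc2cc(OCOC)ccc2Br)C2CCCC1CCC2 | intermediate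
9 | (4R)-4-[2-bromo-5-(methoxymethoxy)phenoxy]-5-[(tert-butyldimethylsilyl)oxy]-5-methylhexan-1-ol | OCCC[C@H](C(C)(C)O[Si](C)(C)C(C)(C)C)Oc1cc(OCOC)ccc1Br | intermediate
10 | (4R)-4-[2-bromo-5-(methoxymethoxy)phenoxy]-5-[(tert-butyldimethylsilyl)oxy]-5-methylhexanal | O=CCC[C@H](C(C)(C)O[Si](C)(C)C(C)(C)C)Oc1cc(OCOC)ccc1Br | intermediate
11 | 4-hydroxy-2,6-dimethoxybenzaldehyde | COc1cc(O)cc(OC)c1C=O | starting material
12 | 2,6-dimethoxy-4-(methoxymethoxy)benzaldehyde | COCOc1cc(OC)c(C=O)c(OC)c1 | intermediate
13 | 1,3-dimethoxy-5-(methoxymethoxy)-2-[(Z)-3-methylbut-1-enyl]benzene (not isolated) | COc1cc(OCOC)cc(OC)c1/C=C\C(C)C | intermediate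
14 | 1,3-dimethoxy-5-(methoxymethoxy)-2-[(E)-3-methylbut-1-enyl]benzene | COc1cc(OCOC)cc(OC)c1/C=C/C(C)C | intermediate
15 | aryllithium from 14, lithium between OMOM and OMe (not isolated) | COc1cc(OCOC)c([Li])c(OC)c1/C=C/C(C)C | intermediate
16 | (4R)-carbinol from 15 and 10, both C1 epimers | COc1cc(OCOC)c(C(O)CC[C@H](C(C)(C)O[Si](C)(C)C(C)(C)C)Oc2cc(OCOC)ccc2Br)c(OC)c1/C=C/C(C)C | intermediate
17 | (4R)-aryl ketone with ring A OMOM | COc1cc(OCOC)c(C(=O)CC[C@H](C(C)(C)O[Si](C)(C)C(C)(C)C)Oc2cc(OCOC)ccc2Br)c(OC)c1/C=C/C(C)C | intermediate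
18 | (4R)-2'-hydroxyaryl ketone | COc1cc(O)c(C(=O)CC[C@H](C(C)(C)O[Si](C)(C)C(C)(C)C)Oc2cc(OCOC)ccc2Br)c(OC)c1/C=C/C(C)C | intermediate
19 | α-(dimethylaminomethylene) ketone from 18 (enaminone; not isolated) | COc1cc(O)c(C(=O)C(=CN(C)C)C[C@H](C(C)(C)O[Si](C)(C)C(C)(C)C)Oc2cc(OCOC)ccc2Br)c(OC)c1/C=C/C(C)C | intermediate
20 | 3-[(2R)-2-[2-bromo-5-(methoxymethoxy)phenoxy]-3-[(tert-butyldimethylsilyl)oxy]-3-methylbutyl]-5,7-dimethoxy-6-[(E)-3-methylbut-1-enyl]chromen-4-one | COc1cc2occ(C[C@H](C(C)(C)O[Si](C)(C)C(C)(C)C)Oc3cc(OCOC)ccc3Br)c(=O)c2c(OC)c1/C=C/C(C)C | intermediate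
21 | (10R)-oxepinoflavone with 5-OMe, 7-OMe, 4'-OMOM, 11-OTBS and 6-[(E)-3-methylbut-1-enyl] | COc1cc2oc3c(c(=O)c2c(OC)c1/C=C/C(C)C)C[C@H](C(C)(C)O[Si](C)(C)C(C)(C)C)Oc1cc(OCOC)ccc1-3 | intermediate
22 | (10R)-oxepinoflavone with 5-OH, 7-OMe, 4'-OMOM and 11-OTBS | COc1cc2oc3c(c(=O)c2c(O)c1/C=C/C(C)C)C[C@H](C(C)(C)O[Si](C)(C)C(C)(C)C)Oc1cc(OCOC)ccc1-3 | intermediate
23 | CNP0216454.1: (10R)-5,4'-dihydroxy-7-methoxy-6-[(E)-3-methylbut-1-enyl]flavone with C3 and 2'-O bridged by CH2–CH[C(CH3)2OH] | COc1cc2oc3c(c(=O)c2c(O)c1/C=C/C(C)C)C[C@H](C(C)(C)O)Oc1cc(O)ccc1-3 | target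

Total step count: 16.
Longest linear sequence: 13 steps (3 → 23, steps 2–7 and 10–16).

Steps most likely to fail

Step 14. The eight-membered palladacycle may form too slowly. Hydrodebromination of ring B or palladation of an sp3 C–H bond could then overtake cleavage of C2–H. The fallback sets out from 20 and returns at 21, and it takes the C–H cleavage away from palladium. Deprotonative zincation of C2–H uses TMPZnCl·LiCl in the presence of MgCl2 (THF, −20 → 25 °C). This is a known way to metalate chromones at C2 and it leaves aryl bromides alone. It should give the C2-chlorozinc chromone F1. Addition of Pd(OAc)2 and SPhos at high dilution and warming to 50 °C then closes the same C2–C1' bond by an intramolecular Negishi coupling to give 21.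

Step 12. The two aryl acetals may be poorly discriminated, so that the ring B MOM group is lost along with the ring A one. The fallback sets out from 17 and returns at 18, and it replaces selective cleavage by selective re-protection. Both aryl MOM ethers are removed on purpose (p-TsOH·H2O, MeOH, 40 °C, with the tertiary TBS ether retained) to give the bromodiphenol ketone F2. One equivalent of MOMCl with i-Pr2NEt in CH2Cl2 at 0 °C then alkylates only the free ring B phenol. The 2'-OH is locked in a hydrogen bond to the ketone and is known to resist such alkylation. This gives 18.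

Step 10. Butyllithium may add across the styrene, or the ortho-lithiation may stay incomplete, which would erode the supply of aryllithium. The fallback sets out from 11 and returns at 15 (and hence 16), and it fixes the metalation site with a halogen placed before the alkene exists.
- NBS (1 equiv, MeCN, 0 °C) brominates one of the two equivalent positions ortho to the phenol and gives 3-bromo-4-hydroxy-2,6-dimethoxybenzaldehyde F3.
- MOMCl with i-Pr2NEt gives 3-bromo-2,6-dimethoxy-4-(methoxymethoxy)benzaldehyde F4.
- The Wittig reaction of step 9 gives the Z-bromostyrene F5, which PhSSPh under light equilibrates to 1-bromo-2,4-dimethoxy-6-(methoxymethoxy)-3-[(E)-3-methylbut-1-enyl]benzene F6.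
- Bromine–lithium exchange with n-BuLi at −78 °C is complete within minutes, long before any carbolithiation, and delivers 15 for the addition to 10.

Further compounds
F1 | step 14 | C2-chlorozinc derivative of chromone 20 | COc1cc2oc([Zn]Cl)c(C[C@H](C(C)(C)O[Si](C)(C)C(C)(C)C)Oc3cc(OCOC)ccc3Br)c(=O)c2c(OC)c1/C=C/C(C)C
F2 | step 12 | (4R)-4-(2-bromo-5-hydroxyphenoxy)-5-[(tert-butyldimethylsilyl)oxy]-1-{6-hydroxy-2,4-dimethoxy-3-[(E)-3-methylbut-1-enyl]phenyl}-5-methylhexan-1-one | COc1cc(O)c(C(=O)CC[C@H](C(C)(C)O[Si](C)(C)C(C)(C)C)Oc2cc(O)ccc2Br)c(OC)c1/C=C/C(C)C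
F3 | step 10 | 3-bromo-4-hydroxy-2,6-dimethoxybenzaldehyde | COc1cc(O)c(Br)c(OC)c1C=O
F4 | step 10 | 3-bromo-2,6-dimethoxy-4-(methoxymethoxy)benzaldehyde | COCOc1cc(OC)c(C=O)c(OC)c1Br
F5 | step 10 | 1-bromo-2,4-dimethoxy-6-(methoxymethoxy)-3-[(Z)-3-methylbut-1-enyl]benzene | COCOc1cc(OC)c(/C=C\C(C)C)c(OC)c1Br
F6 | step 10 | 1-bromo-2,4-dimethoxy-6-(methoxymethoxy)-3-[(E)-3-methylbut-1-enyl]benzene | COCOc1cc(OC)c(/C=C/C(C)C)c(OC)c1Br
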